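**Plan**

1. Late cuts: the C4–O methacrylate ester, the C3=CH2 carbon (Mannich methylenation) and the two silyl ethers. C6–CH2OH is traced back to an ethenyl group and C4–OH to a C4 ketone.
2. Main cut: C4–C5 and C6–C7 of the carbocycle. The array C4(=O)–C5=C6–C7H2 (a tetrasubstituted alkene between the carbinol carbon and the only ring methylene) is the retron of an alkyne inserted into the C(=O)–CH2 bond of a cyclobutanone. The six-membered ring is therefore grown from the four-membered ring C4–C3a–C7a–C7 of a lactone-fused cyclobutanone by the two alkyne carbons of a 1,3-enyne that already carries the side chain.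
3. Forward order: the four-membered ring and the cis-fused oxygen ring come first ([2+2] of dichloroketene with 2,3-dihydrofuran, then C–H oxidation to the lactone). Nickel-catalysed ring expansion then gives the cyclohexenone, followed by C4 reduction, ethenyl → CH2OH, C3 methylenation, acylation and desilylation.
4. Stereochemistry: C3a/C7a are cis from the suprafacial [2+2] and absolute from a lipase resolution. The side-chain centre is bought with (S)-β-citronellene. C4 is set by an oxazaborolidine reduction. The key step makes no stereocentre and touches none.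
5. Helper: the ethenyl group on the alkyne is a temporary regiochemical director for nickel and at the same time the latent hydroxymethyl carbon.

Key step: step 11

Remark: locants are those of the 1-benzofuran-2-one skeleton of the target (O1, C2, C3, C3a, C4 to C7, C7a); TBS = tert-butyl(dimethyl)silyl; (S)-β-citronellene and the (R)-oxazaborolidine are taken as commercial single enantiomers.

**Route**

Step 1
Reactants: 1 2,3-dihydrofuran
Product: 2 (±)-cis-7,7-dichloro-2-oxabicyclo[3.2.0]heptan-6-one (racemate)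
Conditions: Cl3CCOCl, Zn–Cu couple, Et2O–DME, 20 °C
Reagents that add atoms: trichloroacetyl chloride, ClC(=O)C(Cl)(Cl)Cl
Why: Ketene–enol ether [2+2] cycloaddition: dichloroketene made in the flask adds suprafacially to the cyclic enol ether with its carbonyl carbon on the nucleophilic β-carbon, which fixes the cis ring fusion and puts C=O next to the carbon-bearing bridgehead.

Step 2
Reactants: 2 (±)-cis-7,7-dichloro-2-oxabicyclo[3.2.0]heptan-6-one
Product: 3 (±)-cis-2-oxabicyclo[3.2.0]heptan-6-one (racemate)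
Conditions: Zn dust, AcOH, 60 °C
Reagents that add atoms: none
Why: Reductive dechlorination of an α,α-dichloroketone by zinc through zinc enolates that are protonated by acetic acid; the ring fusion is not affected.

Step 3
Reactants: 3 (±)-cis-2-oxabicyclo[3.2.0]heptan-6-one
Product: 4 (±)-endo-2-oxabicyclo[3.2.0]heptan-6-ol (racemate)
Conditions: NaBH4, MeOH, −20 °C
Reagents that add atoms: none
Why: Borohydride should attack the cyclobutanone from the convex face of the cis-fused bicycle and give the endo alcohol, the substrate for the enzymatic resolution.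

Step 4
Reactants: 4 (±)-endo-2-oxabicyclo[3.2.0]heptan-6-ol
Product: 5 (1R,5S,6S)-2-oxabicyclo[3.2.0]heptan-6-ol (recovered unreacted enantiomer)
Conditions: Burkholderia cepacia lipase, vinyl acetate, MTBE, 30 °C, run to just past half conversion; chromatography
Reagents that add atoms: none
Why: Lipase-catalysed kinetic resolution by transesterification: by the empirical size rule for secondary alcohols (bridgehead carbon large, CH2 medium) the (6R)-alcohol should be acetylated faster, so the (1R,5S,6S)-alcohol should remain.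

Step 5
Reactants: 5 (1R,5S,6S)-2-oxabicyclo[3.2.0]heptan-6-ol
Product: 7 (1R,5R)-2-oxabicyclo[3.2.0]heptane-3,6-dione, via bicyclic ketone 6 (not isolated)
Conditions: RuCl3 (5 mol %), NaIO4, MeCN–EtOAc–H2O, 20 °C
Reagents that add atoms: sodium periodate (oxygen, via RuO4), [Na+].[O-]I(=O)(=O)=O
Why: Catalytic RuO4 oxidises the secondary alcohol to the cyclobutanone and then the ether CH2 next to oxygen to the lactone carbonyl (ether-to-lactone C–H oxidation), the methylene being attacked in preference to the strained bridgehead C–H; neither stereocentre is touched.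

Step 6
Reactants: 8 (S)-β-citronellene [(3S)-3,7-dimethylocta-1,6-diene]
Product: 10 (4S)-4-methylhex-5-en-1-ol, via ozonide 9 (not isolated)
Conditions: O3 (1.0 equiv), CH2Cl2, −78 °C; then NaBH4, MeOH, −78 → 0 °C
Reagents that add atoms: ozone, [O-][O+]=O
Why: The electron-rich trisubstituted alkene reacts with ozone much faster than the monosubstituted one, so one equivalent should cleave it selectively, and reductive work-up gives the primary alcohol without touching the allylic stereocentre.

Step 7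
Reactants: 10 (4S)-4-methylhex-5-en-1-ol
Product: 11 tert-butyl(dimethyl){[(4S)-4-methylhex-5-en-1-yl]oxy}silane
Conditions: TBSCl, imidazole, DMF, 20 °C
Reagents that add atoms: tert-butyl(chloro)dimethylsilane, CC(C)(C)[Si](C)(C)Cl
Why: Standard silylation of a primary alcohol with the imidazole-activated silyl chloride.

Step 8
Reactants: 11 tert-butyl(dimethyl){[(4S)-4-methylhex-5-en-1-yl]oxy}silane
Product: 12 tert-butyl{[(4S)-5,6-dibromo-4-methylhexyl]oxy}dimethylsilane (mixture at C5)
Conditions: Br2, CH2Cl2, −78 °C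
Reagents that add atoms: bromine, BrBr
Why: Anti addition of bromine to the terminal alkene through a bromonium ion; the new centre forms as a mixture that is irrelevant because it is destroyed in the next step.

Step 9
Reactants: 12 tert-butyl{[(4S)-5,6-dibromo-4-methylhexyl]oxy}dimethylsilane
Product: 13 tert-butyl(dimethyl){[(4S)-4-methylhex-5-yn-1-yl]oxy}silane
Conditions: NaNH2 (3.3 equiv), NH3(l)–THF, −33 °C; then NH4Cl
Reagents that add atoms: none
Why: Two-fold E2 dehydrobromination gives the terminal alkyne, which is held as its sodium acetylide until the quench, so that no alkyne–allene isomerisation should erode the adjacent stereocentre.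

Step 10
Reactants: 13 tert-butyl(dimethyl){[(4S)-4-methylhex-5-yn-1-yl]oxy}silane, 14 vinyl bromide
Product: 15 tert-butyl(dimethyl){[(4S)-4-methyloct-7-en-5-yn-1-yl]oxy}silane
Conditions: Pd(PPh3)4 (5 mol %), CuI (10 mol %), iPr2NH, THF, 20 °C
Reagents that add atoms: none
Why: Sonogashira coupling (oxidative addition of the alkenyl bromide to zerovalent palladium, copper acetylide transmetalation, reductive elimination) gives the conjugated 1,3-enyne without involving the stereocentre.

Step 11
Reactants: 7 (1R,5R)-2-oxabicyclo[3.2.0]heptane-3,6-dione, 15 tert-butyl(dimethyl){[(4S)-4-methyloct-7-en-5-yn-1-yl]oxy}silane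
Product: 16 (3aR,7aR)-5-[(2S)-5-(TBSO)pentan-2-yl]-6-ethenyl-3,3a,7,7a-tetrahydro-1-benzofuran-2,4-dione
Conditions: Ni(cod)2 (10 mol %), PCy3 (20 mol %), toluene, 100 °C, 15 (1.5 equiv) added slowly
Reagents that add atoms: none
Why: Zerovalent nickel couples the ketone C=O of 7 with the alkyne of 15 by oxidative cyclisation to a spiro oxanickelacyclopentene, β-carbon elimination then breaks the strained C(=O)–CH2 bond of the four-membered ring, and C(sp3)–C(sp2) reductive elimination from the seven-membered divalent nickel metallacycle returns the catalyst; the closest known reaction type is the nickel-catalysed formal [4+2] insertion of internal alkynes into cyclobutanones. The six-membered ring is thus closed by reductive elimination between the migrated CH2 (C7) and the nickel-bound alkyne carbon (C6), after C4–C5 has been made in the oxidative cyclisation. No stereocentre is formed, and C3a and C7a are carried through unchanged because the bond that is cut is the one to the unsubstituted CH2. Regiochemistry on the alkyne is required: the conjugated ethenyl group should bind nickel in an η3 fashion, so the alkyne carbon bearing it stays on the metal while the carbon bearing the branched alkyl group bonds to the carbonyl carbon, as in nickel-mediated couplings of 1,3-enynes with ketones. Site selectivity between the two C(=O)–C bonds is also required and should follow from migration of the less substituted primary carbon rather than the ring-fusion carbon. Relief of cyclobutanone strain drives the step under neutral conditions that should leave the β-acyloxy ketone intact.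

Step 12
Reactants: 16 (3aR,7aR)-5-[(2S)-5-(TBSO)pentan-2-yl]-6-ethenyl-3,3a,7,7a-tetrahydro-1-benzofuran-2,4-dione
Product: 17 (3aS,4S,7aR)-5-[(2S)-5-(TBSO)pentan-2-yl]-6-ethenyl-4-hydroxy-3a,4,7,7a-tetrahydro-1-benzofuran-2(3H)-one
Conditions: (R)-2-methyl-CBS-oxazaborolidine (0.5 equiv), catecholborane, toluene, −78 °C; then aq. NaOH work-up
Reagents that add atoms: none
Why: Corey–Bakshi–Shibata reduction: the oxazaborolidine–borane complex binds the ketone on the side of the smaller sp3 flank (C3a) and, with the substituted alkenyl flank as the large group, the (R)-catalyst should deliver hydride 1,2 to the face that gives the (4S)-alcohol, so C4 is set by the reagent.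

Step 13
Reactants: 17 (3aS,4S,7aR)-5-[(2S)-5-(TBSO)pentan-2-yl]-6-ethenyl-4-hydroxy-3a,4,7,7a-tetrahydro-1-benzofuran-2(3H)-one
Product: 19 (3aS,4S,7aR)-5-[(2S)-5-(TBSO)pentan-2-yl]-4-hydroxy-6-(hydroxymethyl)-3a,4,7,7a-tetrahydro-1-benzofuran-2(3H)-one, via enal 18 (not isolated)
Conditions: OsO4 (2 mol %), NaIO4, 2,6-lutidine, dioxane–H2O, 20 °C; then NaBH4, MeOH, 0 °C
Reagents that add atoms: osmium tetroxide, O=[Os](=O)(=O)=O; sodium periodate, [Na+].[O-]I(=O)(=O)=O
Why: Lemieux–Johnson cleavage: OsO4 should dihydroxylate the monosubstituted ethenyl group far faster than the shielded tetrasubstituted ring alkene, periodate cleaves the diol to the enal, and borohydride reduces the aldehyde in the same flask to the primary allylic alcohol; no stereocentre is affected.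

Step 14
Reactants: 19 (3aS,4S,7aR)-5-[(2S)-5-(TBSO)pentan-2-yl]-4-hydroxy-6-(hydroxymethyl)-3a,4,7,7a-tetrahydro-1-benzofuran-2(3H)-one
Product: 20 (3aS,4S,7aR)-6-[(TBSO)methyl]-5-[(2S)-5-(TBSO)pentan-2-yl]-4-hydroxy-3a,4,7,7a-tetrahydro-1-benzofuran-2(3H)-one
Conditions: TBSCl (1.1 equiv), imidazole, CH2Cl2, −20 → 0 °C
Reagents that add atoms: tert-butyl(chloro)dimethylsilane, CC(C)(C)[Si](C)(C)Cl
Why: Silylation of the unhindered primary allylic hydroxyl should be much faster than that of the secondary C4 hydroxyl flanked by the tetrasubstituted alkene, so one equivalent differentiates them.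

Step 15
Reactants: 20 (3aS,4S,7aR)-6-[(TBSO)methyl]-5-[(2S)-5-(TBSO)pentan-2-yl]-4-hydroxy-3a,4,7,7a-tetrahydro-1-benzofuran-2(3H)-one
Product: 23 (3aS,4S,7aR)-6-[(TBSO)methyl]-5-[(2S)-5-(TBSO)pentan-2-yl]-4-hydroxy-3-methylidene-3a,4,7,7a-tetrahydro-1-benzofuran-2(3H)-one, via Mannich base 21 (not isolated), via ammonium iodide 22 (not isolated)
Conditions: LiN(SiMe3)2 (2.5 equiv), THF, −78 °C; CH2=NMe2+ I−, −78 → 0 °C; then MeI, MeOH–CH2Cl2, 20 °C; then aq. NaHCO3
Reagents that add atoms: Eschenmoser's salt (dimethylmethylideneammonium iodide), C=[N+](C)C.[I-]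
Why: α-Methylenation of a lactone by Mannich reaction of its lithium enolate with Eschenmoser's salt and Hofmann-type elimination of the quaternised amine; the first equivalent of base is taken up by the C4 hydroxyl, and the C3 centre created in 21 is erased on elimination.

Step 16
Reactants: 23 (3aS,4S,7aR)-6-[(TBSO)methyl]-5-[(2S)-5-(TBSO)pentan-2-yl]-4-hydroxy-3-methylidene-3a,4,7,7a-tetrahydro-1-benzofuran-2(3H)-one
Product: 24 (3aR,4S,7aR)-6-[(TBSO)methyl]-5-[(2S)-5-(TBSO)pentan-2-yl]-3-methylidene-2-oxo-2,3,3a,4,7,7a-hexahydro-1-benzofuran-4-yl 2-methylprop-2-enoate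
Conditions: methacrylic anhydride, Et3N, DMAP (0.2 equiv), CH2Cl2, 0 → 20 °C
Reagents that add atoms: methacrylic anhydride, CC(=C)C(=O)OC(=O)C(C)=C
Why: DMAP-catalysed O-acylation of the secondary allylic alcohol with the anhydride proceeds with retention at C4 and should not disturb the α-methylidene lactone.

Step 17
Reactants: 24 (3aR,4S,7aR)-6-[(TBSO)methyl]-5-[(2S)-5-(TBSO)pentan-2-yl]-3-methylidene-2-oxo-2,3,3a,4,7,7a-hexahydro-1-benzofuran-4-yl 2-methylprop-2-enoate
Product: 25 (3aR,4S,7aR)-6-(hydroxymethyl)-5-[(2S)-5-hydroxypentan-2-yl]-3-methylidene-2-oxo-2,3,3a,4,7,7a-hexahydro-1-benzofuran-4-yl 2-methylprop-2-enoate (target)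
Conditions: HF·pyridine, pyridine, THF, 0 → 20 °C
Reagents that add atoms: none
Why: Buffered HF cleaves the two primary silyl ethers under non-basic conditions that should spare the allylic ester and the α-methylidene lactone (no acyl migration, no conjugate addition).

**Compound list**

1 | 2,3-dihydrofuran | C1CC=CO1 | starting material
2 | (±)-cis-7,7-dichloro-2-oxabicyclo[3.2.0]heptan-6-one, racemate, (1S,5R) enantiomer drawn | O=C1C(Cl)(Cl)[C@H]2OCC[C@@H]12 | intermediate
3 | (±)-cis-2-oxabicyclo[3.2.0]heptan-6-one, racemate, (1R,5R) enantiomer drawn | O=C1C[C@H]2OCC[C@@H]12 | intermediate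
4 | (±)-endo-2-oxabicyclo[3.2.0]heptan-6-ol, racemate, (1R,5S,6S) enantiomer drawn | O[C@H]1C[C@H]2OCC[C@@H]12 | intermediate
5 | (1R,5S,6S)-2-oxabicyclo[3.2.0]heptan-6-ol | O[C@H]1C[C@H]2OCC[C@@H]12 | intermediate
6 | (1R,5R)-2-oxabicyclo[3.2.0]heptan-6-one (not isolated) | O=C1C[C@H]2OCC[C@@H]12 | intermediate
7 | (1R,5R)-2-oxabicyclo[3.2.0]heptane-3,6-dione | O=C1C[C@H]2OC(=O)C[C@@H]12 | intermediate
8 | (S)-β-citronellene, (3S)-3,7-dimethylocta-1,6-diene | C=C[C@@H](C)CCC=C(C)C | starting material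
9 | 3,3-dimethyl-5-[(3S)-3-methylpent-4-en-1-yl]-1,2,4-trioxolane (ozonide, not isolated) | C=C[C@@H](C)CCC1OOC(C)(C)O1 | intermediate
10 | (4S)-4-methylhex-5-en-1-ol | C=C[C@@H](C)CCCO | intermediate
11 | tert-butyl(dimethyl){[(4S)-4-methylhex-5-en-1-yl]oxy}silane | C=C[C@@H](C)CCCO[Si](C)(C)C(C)(C)C | intermediate
12 | tert-butyl{[(4S)-5,6-dibromo-4-methylhexyl]oxy}dimethylsilane, mixture at C5 | BrCC(Br)[C@@H](C)CCCO[Si](C)(C)C(C)(C)C | intermediate
13 | tert-butyl(dimethyl){[(4S)-4-methylhex-5-yn-1-yl]oxy}silane | C#C[C@@H](C)CCCO[Si](C)(C)C(C)(C)C | intermediate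
14 | vinyl bromide (bromoethene) | C=CBr | starting material
15 | tert-butyl(dimethyl){[(4S)-4-methyloct-7-en-5-yn-1-yl]oxy}silane | C=CC#C[C@@H](C)CCCO[Si](C)(C)C(C)(C)C | intermediate
16 | (3aR,7aR)-5-[(2S)-5-(TBSO)pentan-2-yl]-6-ethenyl-3,3a,7,7a-tetrahydro-1-benzofuran-2,4-dione | O=C1C([C@@H](C)CCCO[Si](C)(C)C(C)(C)C)=C(C=C)C[C@H]2OC(=O)C[C@@H]12 | intermediate
17 | (3aS,4S,7aR)-5-[(2S)-5-(TBSO)pentan-2-yl]-6-ethenyl-4-hydroxy-3a,4,7,7a-tetrahydro-1-benzofuran-2(3H)-one | O[C@@H]1C([C@@H](C)CCCO[Si](C)(C)C(C)(C)C)=C(C=C)C[C@H]2OC(=O)C[C@@H]12 | intermediate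
18 | (3aS,4S,7aR)-5-[(2S)-5-(TBSO)pentan-2-yl]-4-hydroxy-2-oxo-2,3,3a,4,7,7a-hexahydro-1-benzofuran-6-carbaldehyde (not isolated) | O[C@@H]1C([C@@H](C)CCCO[Si](C)(C)C(C)(C)C)=C(C=O)C[C@H]2OC(=O)C[C@@H]12 | intermediate
19 | (3aS,4S,7aR)-5-[(2S)-5-(TBSO)pentan-2-yl]-4-hydroxy-6-(hydroxymethyl)-3a,4,7,7a-tetrahydro-1-benzofuran-2(3H)-one | O[C@@H]1C([C@@H](C)CCCO[Si](C)(C)C(C)(C)C)=C(CO)C[C@H]2OC(=O)C[C@@H]12 | intermediate
20 | (3aS,4S,7aR)-6-[(TBSO)methyl]-5-[(2S)-5-(TBSO)pentan-2-yl]-4-hydroxy-3a,4,7,7a-tetrahydro-1-benzofuran-2(3H)-one | O[C@@H]1C([C@@H](C)CCCO[Si](C)(C)C(C)(C)C)=C(CO[Si](C)(C)C(C)(C)C)C[C@H]2OC(=O)C[C@@H]12 | intermediate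
21 | 3-[(dimethylamino)methyl] derivative of 20, C3 epimers (Mannich base, not isolated) | O[C@@H]1C([C@@H](C)CCCO[Si](C)(C)C(C)(C)C)=C(CO[Si](C)(C)C(C)(C)C)C[C@H]2OC(=O)C(CN(C)C)[C@@H]12 | intermediate
22 | 3-[(trimethylammonio)methyl] derivative of 20, iodide (not isolated) | O[C@@H]1C([C@@H](C)CCCO[Si](C)(C)C(C)(C)C)=C(CO[Si](C)(C)C(C)(C)C)C[C@H]2OC(=O)C(C[N+](C)(C)C)[C@@H]12.[I-] | intermediate
23 | (3aS,4S,7aR)-6-[(TBSO)methyl]-5-[(2S)-5-(TBSO)pentan-2-yl]-4-hydroxy-3-methylidene-3a,4,7,7a-tetrahydro-1-benzofuran-2(3H)-one | O[C@@H]1C([C@@H](C)CCCO[Si](C)(C)C(C)(C)C)=C(CO[Si](C)(C)C(C)(C)C)C[C@H]2OC(=O)C(=C)[C@@H]12 | intermediate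
24 | (3aR,4S,7aR)-6-[(TBSO)methyl]-5-[(2S)-5-(TBSO)pentan-2-yl]-3-methylidene-2-oxo-2,3,3a,4,7,7a-hexahydro-1-benzofuran-4-yl 2-methylprop-2-enoate | C=C(C)C(=O)O[C@@H]1C([C@@H](C)CCCO[Si](C)(C)C(C)(C)C)=C(CO[Si](C)(C)C(C)(C)C)C[C@H]2OC(=O)C(=C)[C@@H]12 | intermediate
25 | (3aR,4S,7aR)-6-(hydroxymethyl)-5-[(2S)-5-hydroxypentan-2-yl]-3-methylidene-2-oxo-2,3,3a,4,7,7a-hexahydro-1-benzofuran-4-yl 2-methylprop-2-enoate | C=C(C)C(=O)O[C@@H]1C([C@@H](C)CCCO)=C(CO)C[C@H]2OC(=O)C(=C)[C@@H]12 | target

**Count**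

Total steps: 17. Longest linear sequence: 12 steps (steps 1–5 and 11–17; the branch through steps 6–10 and 11–17 is equally long).

**Steps most likely to fail**

Step 11. The conjugated enyne may oligomerise on zerovalent nickel faster than it couples with the hindered, α-substituted cyclobutanone. Any erosion of the alkene-directed regiochemistry would give the transposed enone, and the alkylnickel intermediate could also be lost by elimination of the β-acyloxy group. The fallback sets out from 13 and comes back at 19. C-Silylation (n-BuLi, THF, −78 °C; Me3SiCl) gives tert-butyl(dimethyl){[(4S)-4-methyl-6-(trimethylsilyl)hex-5-yn-1-yl]oxy}silane F1, a non-conjugated alkyne whose silyl group (the larger, metal-stabilising substituent) should stay on nickel. The same nickel-catalysed insertion into 7 then gives (3aR,7aR)-5-[(2S)-5-(TBSO)pentan-2-yl]-6-(trimethylsilyl)-3,3a,7,7a-tetrahydro-1-benzofuran-2,4-dione F2. Reduction as in step 12 gives (3aS,4S,7aR)-5-[(2S)-5-(TBSO)pentan-2-yl]-4-hydroxy-6-(trimethylsilyl)-3a,4,7,7a-tetrahydro-1-benzofuran-2(3H)-one F3. Iododesilylation with N-iodosuccinimide gives (3aS,4S,7aR)-5-[(2S)-5-(TBSO)pentan-2-yl]-4-hydroxy-6-iodo-3a,4,7,7a-tetrahydro-1-benzofuran-2(3H)-one F4. Stille coupling with Bu3SnCH2OH (Pd(PPh3)4, toluene, 80 °C) attaches the hydroxymethyl carbon directly and gives diol 19, so steps 12 and 13 are replaced.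

Step 12. The intrinsic preference of the cis-fused ketone for hydride attack on its convex face may oppose the catalyst and give poor facial selectivity at C4. The fallback sets out from 16 and comes back at 17. Substrate-controlled Luche reduction (NaBH4, CeCl3, MeOH, −78 °C) from the convex face should give (3aS,4R,7aR)-5-[(2S)-5-(TBSO)pentan-2-yl]-6-ethenyl-4-hydroxy-3a,4,7,7a-tetrahydro-1-benzofuran-2(3H)-one F5. A Mitsunobu reaction with chloroacetic acid (PPh3, DIAD, THF) inverts C4 and gives (3aR,4S,7aR)-5-[(2S)-5-(TBSO)pentan-2-yl]-6-ethenyl-2-oxo-2,3,3a,4,7,7a-hexahydro-1-benzofuran-4-yl chloroacetate F6. Mild methanolysis of the labile chloroacetate (K2CO3, MeOH, −20 °C) then returns alcohol 17.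

Step 15. The lithium alkoxide at C4 may attack the lactone carbonyl (translactonisation to the C4 oxygen) or retard enolate formation. The fallback sets out from 20 and comes back at 24. Acylation with propanoic anhydride (Et3N, DMAP) gives (3aR,4S,7aR)-6-[(TBSO)methyl]-5-[(2S)-5-(TBSO)pentan-2-yl]-2-oxo-2,3,3a,4,7,7a-hexahydro-1-benzofuran-4-yl propanoate F7, which has no free hydroxyl. Double deprotonation (LiN(iPr)2, THF, −78 °C) and a two-fold Mannich reaction with Eschenmoser's salt give the bis[(dimethylamino)methyl] compound F8. Exhaustive methylation with MeI gives the bis(trimethylammonium) diiodide F9. Base-induced elimination (aq. NaHCO3) then creates the C3 methylidene and the methacrylate C=CH2 together and gives 24, so step 16 is not needed.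

**Further compounds**

F1 | step 11 | tert-butyl(dimethyl){[(4S)-4-methyl-6-(trimethylsilyl)hex-5-yn-1-yl]oxy}silane | C[Si](C)(C)C#C[C@@H](C)CCCO[Si](C)(C)C(C)(C)C
F2 | step 11 | (3aR,7aR)-5-[(2S)-5-(TBSO)pentan-2-yl]-6-(trimethylsilyl)-3,3a,7,7a-tetrahydro-1-benzofuran-2,4-dione | O=C1C([C@@H](C)CCCO[Si](C)(C)C(C)(C)C)=C([Si](C)(C)C)C[C@H]2OC(=O)C[C@@H]12
F3 | step 11 | (3aS,4S,7aR)-5-[(2S)-5-(TBSO)pentan-2-yl]-4-hydroxy-6-(trimethylsilyl)-3a,4,7,7a-tetrahydro-1-benzofuran-2(3H)-one | O[C@@H]1C([C@@H](C)CCCO[Si](C)(C)C(C)(C)C)=C([Si](C)(C)C)C[C@H]2OC(=O)C[C@@H]12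
F4 | step 11 | (3aS,4S,7aR)-5-[(2S)-5-(TBSO)pentan-2-yl]-4-hydroxy-6-iodo-3a,4,7,7a-tetrahydro-1-benzofuran-2(3H)-one | O[C@@H]1C([C@@H](C)CCCO[Si](C)(C)C(C)(C)C)=C(I)C[C@H]2OC(=O)C[C@@H]12
F5 | step 12 | (3aS,4R,7aR)-5-[(2S)-5-(TBSO)pentan-2-yl]-6-ethenyl-4-hydroxy-3a,4,7,7a-tetrahydro-1-benzofuran-2(3H)-one | O[C@H]1C([C@@H](C)CCCO[Si](C)(C)C(C)(C)C)=C(C=C)C[C@H]2OC(=O)C[C@@H]12
F6 | step 12 | (3aR,4S,7aR)-5-[(2S)-5-(TBSO)pentan-2-yl]-6-ethenyl-2-oxo-2,3,3a,4,7,7a-hexahydro-1-benzofuran-4-yl chloroacetate | ClCC(=O)O[C@@H]1C([C@@H](C)CCCO[Si](C)(C)C(C)(C)C)=C(C=C)C[C@H]2OC(=O)C[C@@H]12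
F7 | step 15 | (3aR,4S,7aR)-6-[(TBSO)methyl]-5-[(2S)-5-(TBSO)pentan-2-yl]-2-oxo-2,3,3a,4,7,7a-hexahydro-1-benzofuran-4-yl propanoate | CCC(=O)O[C@@H]1C([C@@H](C)CCCO[Si](C)(C)C(C)(C)C)=C(CO[Si](C)(C)C(C)(C)C)C[C@H]2OC(=O)C[C@@H]12
F8 | step 15 | bis-Mannich base of F7: 3-[(dimethylamino)methyl] lactone, 3-(dimethylamino)-2-methylpropanoate ester (epimer mixture) | CC(CN(C)C)C(=O)O[C@@H]1C([C@@H](C)CCCO[Si](C)(C)C(C)(C)C)=C(CO[Si](C)(C)C(C)(C)C)C[C@H]2OC(=O)C(CN(C)C)[C@@H]12
F9 | step 15 | bis(trimethylammonium) diiodide from F8 | CC(C[N+](C)(C)C)C(=O)O[C@@H]1C([C@@H](C)CCCO[Si](C)(C)C(C)(C)C)=C(CO[Si](C)(C)C(C)(C)C)C[C@H]2OC(=O)C(C[N+](C)(C)C)[C@@H]12.[I-].[I-]
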